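**Strategy.** The route rests on disconnecting the two alkenyl groups of cyclohexane ring C5–C10. The vinyl on quaternary C10 and the isopropenyl on C5 are cis, so C1 and C4 can be joined in a cis-fused cyclobutane that ethylene later opens. One enantioselective enone–allene [2+2] photocycloaddition forms C10–C1 and C5–C4, the four-membered ring and both stereocentres (C10, C5); the exocyclic methylene on C4 becomes the isopropenyl methyl. The precursors are 3-methylcyclohex-2-en-1-one and propadiene. The C6 ketone then serves to build C8–O, C7–C11 and the cis-lactone, before alkene isomerisation and ethenolysis.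

Key step: step 1

Remark (convention and assumption): atoms carry the target numbering (ring C5–C10, lactone carbons C11 and C12, cyclobutane carbons C1 and C4). Bicyclo[4.2.0]octane locants 1,2,3,4,5,6,7,8 correspond to C5, C6, C7, C8, C9, C10, C1, C4. α is the ring face bearing the cyclobutane bonds (later vinyl and isopropenyl), β the face of the C10 methyl. The Lewis-acid enantiomer is assumed to be the one that shields the Si face of C10.

Design note: the C11 methyl is introduced last, by alkylation of the lactone enolate, because an intermolecular pyruvate aldol offers no reliable control of the quaternary C11 centre. Ethyl glyoxylate therefore replaces a pyruvate ester.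

**Step 1**
Reactants: 1 3-methylcyclohex-2-en-1-one; 2 propadiene
Product: 3 (1R,6S)-6-methyl-8-methylidenebicyclo[4.2.0]octan-2-one
Conditions: 2 (excess), AlBr3-activated oxazaborolidine from α,α-bis(3,5-dimethylphenyl)prolinol and 2,4,6-trifluorophenylboronic acid (50 mol%), CH2Cl2, hν 366 nm, −75 °C; filtration through basic Al2O3
Reagents that add atoms: none
Why: Coordination of the chiral Lewis acid to the carbonyl of 1 shifts its absorption so that 366 nm light excites essentially only the complexed enone, whose triplet bonds through the α-carbon C5 to the central allene carbon C4 to give a 1,4-biradical (tertiary radical at C10, allyl-type radical ending at C1) that closes the C10–C1 bond after spin inversion. The closest known reactions are the head-to-head enone–allene [2+2] photocycloaddition to methylidenecyclobutanes and the oxazaborolidine–AlBr3-catalysed enantioselective intermolecular [2+2] photocycloaddition of cyclohexenones with simple alkenes. The one new ring, the cyclobutane C10–C1–C4–C5, closes by radical–radical combination of this 1,4-biradical (a stepwise intermolecular [2+2]), and only the cis fusion to the six-membered ring is retained because any trans-fused adduct epimerises at C5 on basic alumina. C10 is set by the catalyst, whose aryl groups shield the Si face of the enone β-carbon so that the allene bonds on the Re (α) face, and C5 then follows from the cis ring fusion. The step needs head-to-head regioselectivity, which is intrinsic to cyclohexenone–allene pairs (central allene carbon on the α-carbon), and suppression of the racemic background, which long-wavelength irradiation at −75 °C and the high catalyst loading should secure.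

**Step 2**
Reactants: 3 (1R,6S)-6-methyl-8-methylidenebicyclo[4.2.0]octan-2-one
Product: 5 (1R,6S)-6-methyl-8-methylidenebicyclo[4.2.0]oct-3-en-2-one, via lithium enolate 4 (not isolated)
Conditions: LDA, THF, −78 °C; then PhS(Cl)=N-t-Bu, −78 °C
Reagents that add atoms: none
Why: Kinetic deprotonation at the C7 methylene rather than the hindered ring-fusion C5–H, followed by Mukaiyama dehydrogenation (sulfenylation of the enolate by the sulfinimidoyl chloride and syn-elimination of the sulfenamide), can only give the C7=C8 enone because C10 is quaternary, and no stereocentre is touched.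

**Step 3**
Reactants: 5 (1R,6S)-6-methyl-8-methylidenebicyclo[4.2.0]oct-3-en-2-one; 6 ethyl glyoxylate
Product: 9 ethyl 2-hydroxy-2-[(1R,6R)-4-hydroxy-6-methyl-8-methylidene-2-oxobicyclo[4.2.0]octan-3-yl]acetate (4-OH β; 3-substituent α; both epimers at carbinol carbon C11), via boron enolate 7 (not isolated), via boron aldolate 8 (not isolated)
Conditions: B2pin2 (1.05 equiv), CuCl (5 mol%), Xantphos (5 mol%), NaOtBu (10 mol%), THF, rt, no protic additive; then 6, −78 → 0 °C; then NaBO3·4H2O, THF/H2O, 0 °C → rt
Reagents that add atoms: sodium perborate [Na+].[O-]OB=O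
Why: In this conjugate borylation–aldol domino the copper boryl (univalent copper) should add syn across C7=C8 from the convex β face, because the α face is screened over both alkene carbons by the quasi-axial cyclobutane carbons C4 and C1; without a protic additive the enolate is turned over to boron enolate 7, formed regiospecifically at C7, which adds to the aldehyde anti to the C8 boryl group (C7 side chain α, also the equatorial position), and perborate then replaces C–B by C–OH with retention, while C11 is left unselective on purpose because it is reset in step 6.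

**Step 4**
Reactants: 9 ethyl 2-hydroxy-2-[(1R,6R)-4-hydroxy-6-methyl-8-methylidene-2-oxobicyclo[4.2.0]octan-3-yl]acetate
Product: 10 ethyl 2-(tert-butyldimethylsilyloxy)-2-[(1R,6R)-4-(tert-butyldimethylsilyloxy)-6-methyl-8-methylidene-2-oxobicyclo[4.2.0]octan-3-yl]acetate (4-OTBS β; 3-substituent α; both C11 epimers)
Conditions: TBSOTf (2.5 equiv), 2,6-lutidine, CH2Cl2, −78 → −20 °C
Reagents that add atoms: tert-butyldimethylsilyl triflate CC(C)(C)[Si](C)(C)OS(=O)(=O)C(F)(F)F
Why: Silylation of both secondary alcohols under non-enolising conditions closes the retro-aldol and dehydration pathways of the two β-hydroxy ketone units and affects no stereocentre.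

**Step 5**
Reactants: 10 bis-TBS keto ester
Product: 12 bis-TBS tricyclic lactone (γ-lactone C6–O–C12 cis-fused on the α face; 8β-OTBS; 11-OTBS as both epimers; C4 methylidene), via lithium alkoxide 11 (not isolated)
Conditions: LiBH(s-Bu)3 (L-Selectride), THF, −78 °C → rt; aq. NH4Cl
Reagents that add atoms: none
Why: In this diastereoselective ketone reduction with lactonisation the bulky hydride should attack C6 equatorially from the β face, anti to both flanking α-oriented substituents (C5–C4 and the C7 side chain), which sets C6 as the axial α-alkoxide cis to the C7 side chain, and this alkoxide closes the five-membered lactone on the ethyl ester with loss of ethoxide.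

**Step 6**
Reactants: 12 bis-TBS tricyclic lactone
Product: 14 11-methyl lactone (11-methyl exo; 11-OTBS endo; 8β-OTBS; C4 methylidene), via lithium enolate 13 (not isolated)
Conditions: LDA, THF, −78 °C; then MeI, DMPU, −78 → −40 °C
Reagents that add atoms: iodomethane CI
Why: In this lactone enolate alkylation both C11 epimers converge on one planar enolate and iodomethane should enter on the convex face of the cis-fused lactone, anti to the C7–C8 bond, so that the methyl is exo and the silyloxy group endo, which is the C11 configuration of the target.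

**Step 7**
Reactants: 14 11-methyl lactone
Product: 15 4-methylcyclobutene lactone (C1=C4 endocyclic; otherwise as 14)
Conditions: chloro[N,N′-bis(3,5-di-tert-butylsalicylidene)-1,2-cyclohexanediaminato]cobalt (trivalent cobalt, 3 mol%), PhSiH3 (3 mol%), benzene, rt; unreacted 14 is recycled
Reagents that add atoms: none
Why: In this cobalt hydride HAT alkene isomerisation, hydrogen-atom transfer to the exocyclic CH2 gives the tertiary C4 cyclobutyl radical, and back-abstraction by divalent cobalt should occur at the accessible C1 methylene rather than at the shielded ring-fusion C5–H, giving the slightly more stable endocyclic trisubstituted alkene without touching a stereocentre.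

**Step 8**
Reactants: 15 4-methylcyclobutene lactone
Product: 16 3,4-bis(tert-butyldimethylsilyloxy)-6-ethenyl-3,6-dimethyl-7-(prop-1-en-2-yl)hexahydro-1-benzofuran-2(3H)-one (target configuration at all six stereocentres)
Conditions: RuCl2(H2IMes)(=CH–C6H4-2-O-i-Pr) (second-generation Hoveyda–Grubbs catalyst, 5 mol%), ethylene (1 atm), CH2Cl2, 40 °C
Reagents that add atoms: ethylene C=C
Why: In this ring-opening metathesis with ethylene the ruthenium methylidene should add to the strained cyclobutene with the metal on the less substituted C1, cycloreversion releases the ring strain and unveils the isopropenyl group on C5, and ethylene cleaves the C1 alkylidene to the vinyl group, while C5 and C10 are untouched so that the two alkenyl groups stay cis.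

**Step 9**
Reactants: 16 bis-TBS diene lactone
Product: 17 6-ethenyl-3,4-dihydroxy-3,6-dimethyl-7-(prop-1-en-2-yl)hexahydro-1-benzofuran-2(3H)-one (target configuration)
Conditions: aq. HF, MeCN, 0 °C → rt
Reagents that add atoms: none
Why: Fluoride-mediated desilylation should cleave both silyl ethers while the lactone and the alkenes are inert to dilute HF, and no stereocentre changes.

**Step 10**
Reactants: 17 diol lactone; 18 3-methylbut-3-enoic acid
Product: 19 8-O-(3-methylbut-3-enoyl) ester of 17 (free tertiary 11-OH)
Conditions: EDC·HCl, DMAP (10 mol%), CH2Cl2, 0 °C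
Reagents that add atoms: none
Why: Steglich esterification should be selective for the secondary equatorial C8–OH over the tertiary C11–OH, and low temperature with only catalytic DMAP keeps the β,γ-double bond of the acyl group out of conjugation.

**Step 11**
Reactants: 19 C8 ester with free 11-OH
Product: 20 (3S,3aS,4R,6S,7R,7aR)-3-(acetyloxy)-6-ethenyl-3,6-dimethyl-2-oxo-7-(prop-1-en-2-yl)octahydro-1-benzofuran-4-yl 3-methylbut-3-enoate (CNP0106639.1)
Conditions: Ac2O, DMAP, Et3N, CH2Cl2, rt → 40 °C
Reagents that add atoms: acetic anhydride CC(=O)OC(C)=O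
Why: DMAP-catalysed acylation should convert the remaining tertiary α-hydroxy lactone alcohol into the acetate with retention at C11 under conditions too weakly basic to isomerise the 3-methylbut-3-enoate.

**Compound list**

1 | 3-methylcyclohex-2-en-1-one | CC1=CC(=O)CCC1 | starting material
2 | propadiene | C=C=C | starting material
3 | (1R,6S)-6-methyl-8-methylidenebicyclo[4.2.0]octan-2-one | O=C1CCC[C@@]2(C)CC(=C)[C@@H]12 | intermediate
4 | lithium enolate of 3 (C6=C7) | [Li+].[O-]C1=CCC[C@@]2(C)CC(=C)[C@@H]12 | intermediate (not isolated)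
5 | (1R,6S)-6-methyl-8-methylidenebicyclo[4.2.0]oct-3-en-2-one | O=C1C=CC[C@@]2(C)CC(=C)[C@@H]12 | intermediate
6 | ethyl glyoxylate | O=CC(=O)OCC | starting material
7 | pinacolboron enolate with 8β-Bpin | CC1(C)OB(OC2=C[C@H](B3OC(C)(C)C(C)(C)O3)C[C@@]4(C)CC(=C)[C@@H]24)OC1(C)C | intermediate (not isolated)
8 | boron aldolate (8β-Bpin, C7 side chain α, C11–O–Bpin, both C11 epimers) | O=C1[C@@H](C(OB2OC(C)(C)C(C)(C)O2)C(=O)OCC)[C@H](B3OC(C)(C)C(C)(C)O3)C[C@@]4(C)CC(=C)[C@@H]14 | intermediate (not isolated)
9 | ethyl 2-hydroxy-2-[(1R,6R)-4-hydroxy-6-methyl-8-methylidene-2-oxobicyclo[4.2.0]octan-3-yl]acetate (4-OH β, 3-substituent α, both C11 epimers) | O=C1[C@@H](C(O)C(=O)OCC)[C@H](O)C[C@@]2(C)CC(=C)[C@@H]12 | intermediate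
10 | bis-TBS ether of 9 | O=C1[C@@H](C(O[Si](C)(C)C(C)(C)C)C(=O)OCC)[C@H](O[Si](C)(C)C(C)(C)C)C[C@@]2(C)CC(=C)[C@@H]12 | intermediate
11 | lithium alkoxide of the C6 α-alcohol from 10 | [Li+].[O-][C@H]1[C@@H](C(O[Si](C)(C)C(C)(C)C)C(=O)OCC)[C@H](O[Si](C)(C)C(C)(C)C)C[C@@]2(C)CC(=C)[C@@H]12 | intermediate (not isolated)
12 | bis-TBS tricyclic lactone (lactone cis-fused on the α face, 8β-OTBS, 11-OTBS both epimers, C4 methylidene) | C=C3C[C@]1(C)C[C@@H](O[Si](C)(C)C(C)(C)C)[C@H]2[C@H](OC(=O)C2O[Si](C)(C)C(C)(C)C)[C@@H]13 | intermediate
13 | lithium enolate of 12 (C11=C12) | C=C3C[C@]1(C)C[C@@H](O[Si](C)(C)C(C)(C)C)[C@H]2[C@H](OC([O-])=C2O[Si](C)(C)C(C)(C)C)[C@@H]13.[Li+] | intermediate (not isolated)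
14 | 11-methyl lactone (11-methyl exo, 11-OTBS endo, C4 methylidene) | C=C3C[C@]1(C)C[C@@H](O[Si](C)(C)C(C)(C)C)[C@H]2[C@H](OC(=O)[C@@]2(C)O[Si](C)(C)C(C)(C)C)[C@@H]13 | intermediate
15 | 4-methylcyclobutene lactone (C1=C4) | CC3=C[C@]1(C)C[C@@H](O[Si](C)(C)C(C)(C)C)[C@H]2[C@H](OC(=O)[C@@]2(C)O[Si](C)(C)C(C)(C)C)[C@@H]13 | intermediate
16 | 3,4-bis(tert-butyldimethylsilyloxy)-6-ethenyl-3,6-dimethyl-7-(prop-1-en-2-yl)hexahydro-1-benzofuran-2(3H)-one (target configuration) | C=C[C@]1(C)C[C@@H](O[Si](C)(C)C(C)(C)C)[C@H]2[C@H](OC(=O)[C@@]2(C)O[Si](C)(C)C(C)(C)C)[C@@H]1C(=C)C | intermediate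
17 | 6-ethenyl-3,4-dihydroxy-3,6-dimethyl-7-(prop-1-en-2-yl)hexahydro-1-benzofuran-2(3H)-one (target configuration) | C=C[C@]1(C)C[C@@H](O)[C@H]2[C@H](OC(=O)[C@@]2(C)O)[C@@H]1C(=C)C | intermediate
18 | 3-methylbut-3-enoic acid | C=C(C)CC(=O)O | starting material
19 | C8 3-methylbut-3-enoate of 17 with free 11-OH | C=C[C@]1(C)C[C@@H](OC(=O)CC(=C)C)[C@H]2[C@H](OC(=O)[C@@]2(C)O)[C@@H]1C(=C)C | intermediate
20 | (3S,3aS,4R,6S,7R,7aR)-3-(acetyloxy)-6-ethenyl-3,6-dimethyl-2-oxo-7-(prop-1-en-2-yl)octahydro-1-benzofuran-4-yl 3-methylbut-3-enoate | C=C[C@]1(C)C[C@@H](OC(=O)CC(=C)C)[C@H]2[C@H](OC(=O)[C@@]2(C)OC(C)=O)[C@@H]1C(=C)C | target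

**Step count.** Total: 11 steps. Longest linear sequence: 11 steps (1 → 20); 2, 6 and 18 are commercial.

**Steps most likely to fail**

1. Step 1. Enantioselectivity may erode through excitation of uncomplexed enone, or propadiene may oligomerise on the strong Lewis acid. Fallback, setting out from 1 and 2 and returning at 3: the uncatalysed photocycloaddition (hν 350 nm, THF, −78 °C, basic Al2O3) should give the racemic cis-fused ketone F1. Corey–Bakshi–Shibata reduction (BH3·SMe2 with the Me-CBS oxazaborolidine enantiomer matched to the convex face of the (1R,6S) ketone) should turn the two enantiomers into diastereomeric alcohols: the α-alcohol of the wanted series F2 and the alcohol of the enantiomeric series F3, separable by chromatography. Dess–Martin oxidation of F2 returns to 3.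

2. Step 3. Turnover and trapping of the boron enolate without a protic additive may be incomplete, or facial selectivity at C8 may be insufficient under substrate control. Fallback, setting out from 5 and returning at 10: protic, ligand-controlled conjugate borylation (B2pin2, CuCl, a Josiphos ligand of the enantiomer matched to β-face delivery, NaOtBu, MeOH, THF) gives the β-boryl ketone F4, and NaBO3·4H2O oxidation gives the β-hydroxy ketone F5. TBSCl and imidazole give the silyl ether F6. Enolisation at the C7 methylene with (c-Hex)2BCl and Et3N gives the boron enolate F7, addition of 6 gives the boron aldolate F8, and buffered aqueous methanol work-up gives the hydroxy ester F9. TBSOTf and 2,6-lutidine then give 10.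

3. Step 7. Hydrogen abstraction may occur at C5 and lead to the tetrasubstituted ring-fusion alkene, or the exocyclic/endocyclic equilibrium may be unfavourable. Fallback, setting out from 14 and returning at 15: Lemieux–Johnson cleavage of the only alkene (OsO4 cat., NaIO4, 2,6-lutidine, dioxane/H2O) gives the cyclobutanone F10. Kinetic deprotonation at the C1 methylene with KN(SiMe3)2 at −78 °C gives the potassium enolate F11, which PhNTf2 traps as the enol triflate F12. Negishi coupling with MeZnCl and Pd(PPh3)4 gives 15 with the double bond fixed between C1 and C4.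

**Further compounds**

F1 | step 1 | racemic cis-6-methyl-8-methylidenebicyclo[4.2.0]octan-2-one (both enantiomers) | O=C1CCC[C@@]2(C)CC(=C)[C@@H]12.O=C1CCC[C@]2(C)CC(=C)[C@H]12
F2 | step 1 | (1R,6S)-series 2-ol, OH α (cis to the cyclobutane) | O[C@H]1CCC[C@@]2(C)CC(=C)[C@@H]12
F3 | step 1 | (1S,6R)-series 2-ol, OH trans to the cyclobutane | O[C@H]1CCC[C@]2(C)CC(=C)[C@H]12
F4 | step 3 | (1R,6S)-6-methyl-8-methylidene-4β-(pinacolboryl)bicyclo[4.2.0]octan-2-one | O=C1C[C@H](B2OC(C)(C)C(C)(C)O2)C[C@@]3(C)CC(=C)[C@@H]13
F5 | step 3 | (1R,6R)-4β-hydroxy-6-methyl-8-methylidenebicyclo[4.2.0]octan-2-one | O=C1C[C@H](O)C[C@@]2(C)CC(=C)[C@@H]12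
F6 | step 3 | TBS ether of F5 | O=C1C[C@H](O[Si](C)(C)C(C)(C)C)C[C@@]2(C)CC(=C)[C@@H]12
F7 | step 3 | dicyclohexylboron enolate of F6 (C6=C7) | C1CCC(CC1)B(OC2=C[C@H](O[Si](C)(C)C(C)(C)C)C[C@@]3(C)CC(=C)[C@@H]23)C1CCCCC1
F8 | step 3 | dicyclohexylboron aldolate (C7 side chain α, both C11 epimers) | O=C1[C@@H](C(OB(C2CCCCC2)C2CCCCC2)C(=O)OCC)[C@H](O[Si](C)(C)C(C)(C)C)C[C@@]3(C)CC(=C)[C@@H]13
F9 | step 3 | ethyl 2-hydroxy-2-[(1R,6R)-4β-(tert-butyldimethylsilyloxy)-6-methyl-8-methylidene-2-oxobicyclo[4.2.0]octan-3α-yl]acetate (both C11 epimers) | O=C1[C@@H](C(O)C(=O)OCC)[C@H](O[Si](C)(C)C(C)(C)C)C[C@@]2(C)CC(=C)[C@@H]12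
F10 | step 7 | C4 cyclobutanone derived from 14 | O=C3C[C@]1(C)C[C@@H](O[Si](C)(C)C(C)(C)C)[C@H]2[C@H](OC(=O)[C@@]2(C)O[Si](C)(C)C(C)(C)C)[C@@H]13
F11 | step 7 | potassium enolate of F10 (C1=C4) | [K+].[O-]C3=C[C@]1(C)C[C@@H](O[Si](C)(C)C(C)(C)C)[C@H]2[C@H](OC(=O)[C@@]2(C)O[Si](C)(C)C(C)(C)C)[C@@H]13
F12 | step 7 | C4 enol triflate (C1=C4) | O=S(=O)(OC3=C[C@]1(C)C[C@@H](O[Si](C)(C)C(C)(C)C)[C@H]2[C@H](OC(=O)[C@@]2(C)O[Si](C)(C)C(C)(C)C)[C@@H]13)C(F)(F)F
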